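**Retrosynthetic overview**
- The target is a 3,7,8-trimethoxyflavone with a 2'-hydroxy-4',5'-dimethoxyphenyl ring B; the last step frees the 2'-OH from benzyl ether 15.
- The strategy rests on the C2=C3 enol-ether double bond of pyranone ring C: C2 carries O1 and ring B, C3 carries the methoxy group and is bonded to the C4 ketone. This bond is cut as an olefin, C2 coming from an aryl ester carbonyl and C3 from a methoxy-substituted acyl ylide carbon (intramolecular ester Wittig reaction of 13).
- Ylide 13 comes from acid chloride 9 and two equivalents of Ph3P=CHOMe (C3–C4 bond by C-acylation of the ylide).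
- Acid chloride 9 comes from aldehyde 7 by oxidation; 7 is the ester of 2-hydroxy-3,4-dimethoxybenzaldehyde (ring A, future O1) with 2-(benzyloxy)-4,5-dimethoxybenzoyl chloride (ring B, future C2).
- Rings A and B are bought; ring C is the only ring formed, in step 8.

Key step: step 8

Remark: the target has no stereocentre, so no stereocontrol is needed; the 2'-OH is carried as a benzyl ether from step 1 to step 9 so that it cannot be acylated, and ring A is introduced as the aldehyde so that its carboxyl group is made only after the phenol has been esterified.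

**Route**

Step 1
Reactants: 1 2-hydroxy-4,5-dimethoxybenzoic acid
Product: 2 benzyl 2-(benzyloxy)-4,5-dimethoxybenzoate
Conditions: BnBr (2.4 equiv), K2CO3, DMF, 60 °C
Reagents that add atoms: benzyl bromide, BrCc1ccccc1
Why: Williamson etherification of the phenoxide and O-alkylation of the carboxylate occur in one pot, and since both acidic sites are to be benzylated no selectivity is needed.

Step 2
Reactants: 2 benzyl 2-(benzyloxy)-4,5-dimethoxybenzoate
Product: 4 2-(benzyloxy)-4,5-dimethoxybenzoic acid, via sodium carboxylate 3 (not isolated)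
Conditions: NaOH, MeOH/THF/H2O, 60 °C; then aq. HCl
Reagents that add atoms: sodium hydroxide, [Na+].[OH-]
Why: Saponification cleaves only the benzyl ester, because the aryl benzyl ether and the methyl ethers are inert to hydroxide.

Step 3
Reactants: 4 2-(benzyloxy)-4,5-dimethoxybenzoic acid
Product: 5 2-(benzyloxy)-4,5-dimethoxybenzoyl chloride
Conditions: (COCl)2, cat. DMF, CH2Cl2, 0 °C to rt; evaporate
Reagents that add atoms: oxalyl chloride, ClC(=O)C(=O)Cl
Why: DMF-catalysed acid chloride formation with oxalyl chloride runs at room temperature, gives only gaseous by-products and leaves the ortho benzyl ether intact.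

Step 4
Reactants: 5 2-(benzyloxy)-4,5-dimethoxybenzoyl chloride; 6 2-hydroxy-3,4-dimethoxybenzaldehyde
Product: 7 2-formyl-5,6-dimethoxyphenyl 2-(benzyloxy)-4,5-dimethoxybenzoate
Conditions: Et3N, cat. DMAP, CH2Cl2, 0 °C to rt
Reagents that add atoms: none
Why: DMAP-catalysed O-acylation of a phenol by an acid chloride should overcome the hydrogen bonding and flanking of the salicylaldehyde OH, and the non-enolisable aldehyde cannot interfere.

Step 5
Reactants: 7 2-formyl-5,6-dimethoxyphenyl 2-(benzyloxy)-4,5-dimethoxybenzoate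
Product: 8 2-{[2-(benzyloxy)-4,5-dimethoxybenzoyl]oxy}-3,4-dimethoxybenzoic acid
Conditions: NaClO2, NaH2PO4, 2-methyl-2-butene (excess), t-BuOH/THF/H2O, 0 °C to rt
Reagents that add atoms: sodium chlorite, [Na+].[O-]Cl=O
Why: Pinnick oxidation converts the aryl aldehyde into the acid in a weakly acidic buffer in which the aryl ester is not hydrolysed, while 2-methyl-2-butene traps the hypochlorous acid before it can chlorinate the electron-rich rings.

Step 6
Reactants: 8 2-{[2-(benzyloxy)-4,5-dimethoxybenzoyl]oxy}-3,4-dimethoxybenzoic acid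
Product: 9 2-{[2-(benzyloxy)-4,5-dimethoxybenzoyl]oxy}-3,4-dimethoxybenzoyl chloride
Conditions: (COCl)2, cat. DMF, CH2Cl2, 0 °C to rt; evaporate, use crude
Reagents that add atoms: oxalyl chloride, ClC(=O)C(=O)Cl
Why: DMF-catalysed acid chloride formation is neutral and anhydrous, conditions under which O-acylsalicyloyl chlorides are stable and the aryl ester and benzyl ether are untouched.

Step 7
Reactants: 9 2-{[2-(benzyloxy)-4,5-dimethoxybenzoyl]oxy}-3,4-dimethoxybenzoyl chloride; 10 (methoxymethyl)triphenylphosphonium chloride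
Product: 13 2-[2-methoxy-2-(triphenylphosphoranylidene)acetyl]-5,6-dimethoxyphenyl 2-(benzyloxy)-4,5-dimethoxybenzoate, via methoxymethylenetriphenylphosphorane 11 (not isolated), via acylphosphonium chloride 12 (not isolated)
Conditions: 10 (2.05 equiv), n-BuLi (2.0 equiv), THF, −78 to 0 °C; then add 9 in THF, −78 to 0 °C; filter off recovered 10, concentrate at or below rt
Reagents that add atoms: none
Why: This is the Bestmann C-acylation of a non-stabilised phosphorus ylide by an acid chloride with transylidation, in which one equivalent of 11 attacks the acid chloride (far more electrophilic at −78 °C than the hindered, electron-rich aryl ester) and the second deprotonates salt 12 to the stabilised acyl ylide 13, returning 10.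

Step 8
Reactants: 13 2-[2-methoxy-2-(triphenylphosphoranylidene)acetyl]-5,6-dimethoxyphenyl 2-(benzyloxy)-4,5-dimethoxybenzoate
Product: 15 2-[2-(benzyloxy)-4,5-dimethoxyphenyl]-3,7,8-trimethoxy-4H-chromen-4-one, via oxaphosphetane 14 (not isolated)
Conditions: toluene (0.02 M), reflux, N2
Reagents that add atoms: none
Why: The ylide carbon C3 of 13 adds to the carbonyl carbon of the ortho aryl ester (the future C2) in a 6-exo-trig closure that forms the C2–C3 bond and ring C and gives the ring-fused 1,2-oxaphosphetane 14, whose cycloreversion expels Ph3PO and leaves the C2=C3 double bond with the former ester oxygen as O1. The closest known reaction type is the intramolecular Wittig olefination of an ester carbonyl by an acyl-stabilised phosphorus ylide, as used to close chromones from 2-acyloxyphenacylidene phosphoranes. No stereocentre is formed in 15, and the two transient ones in 14 vanish on elimination. The step needs attack by carbon on the neighbouring ester in preference to intermolecular olefination and to acyl transfer onto the enolate oxygen: the ortho placement holds C3 next to C2, dilution disfavours bimolecular paths, and O-acyl transfer is reversible whereas loss of Ph3PO is not. The methoxy group on C3 weakens the stabilisation of the ylide and so raises its nucleophilicity, which should offset the low electrophilicity of the electron-rich aroyl ester and place the 3-OMe without any later oxidation at C3.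

Step 9
Reactants: 15 2-[2-(benzyloxy)-4,5-dimethoxyphenyl]-3,7,8-trimethoxy-4H-chromen-4-one
Product: 16 2-(2-hydroxy-4,5-dimethoxyphenyl)-3,7,8-trimethoxy-4H-chromen-4-one (CID10548300)
Conditions: H2 (1 atm), 10% Pd/C, EtOAc/MeOH, rt
Reagents that add atoms: none
Why: Hydrogenolysis of the aryl benzyl ether over palladium on carbon at atmospheric pressure should leave the methyl ethers and the tetrasubstituted, vinylogous-ester C2=C3 bond of the chromone untouched.

**Compound list**
1 | 2-hydroxy-4,5-dimethoxybenzoic acid | COc1cc(O)c(C(=O)O)cc1OC | starting material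
2 | benzyl 2-(benzyloxy)-4,5-dimethoxybenzoate | COc1cc(OCc2ccccc2)c(C(=O)OCc2ccccc2)cc1OC | intermediate
3 | sodium 2-(benzyloxy)-4,5-dimethoxybenzoate (formed in the flask) | COc1cc(OCc2ccccc2)c(C(=O)[O-])cc1OC.[Na+] | intermediate
4 | 2-(benzyloxy)-4,5-dimethoxybenzoic acid | COc1cc(OCc2ccccc2)c(C(=O)O)cc1OC | intermediate
5 | 2-(benzyloxy)-4,5-dimethoxybenzoyl chloride | COc1cc(OCc2ccccc2)c(C(=O)Cl)cc1OC | intermediate
6 | 2-hydroxy-3,4-dimethoxybenzaldehyde | COc1ccc(C=O)c(O)c1OC | starting material
7 | 2-formyl-5,6-dimethoxyphenyl 2-(benzyloxy)-4,5-dimethoxybenzoate | COc1ccc(C=O)c(OC(=O)c2cc(OC)c(OC)cc2OCc2ccccc2)c1OC | intermediate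
8 | 2-{[2-(benzyloxy)-4,5-dimethoxybenzoyl]oxy}-3,4-dimethoxybenzoic acid | COc1ccc(C(=O)O)c(OC(=O)c2cc(OC)c(OC)cc2OCc2ccccc2)c1OC | intermediate
9 | 2-{[2-(benzyloxy)-4,5-dimethoxybenzoyl]oxy}-3,4-dimethoxybenzoyl chloride | COc1ccc(C(=O)Cl)c(OC(=O)c2cc(OC)c(OC)cc2OCc2ccccc2)c1OC | intermediate
10 | (methoxymethyl)triphenylphosphonium chloride | COC[P+](c1ccccc1)(c1ccccc1)c1ccccc1.[Cl-] | starting material
11 | methoxymethylenetriphenylphosphorane (formed in the flask) | COC=P(c1ccccc1)(c1ccccc1)c1ccccc1 | intermediate
12 | {2-[2-{[2-(benzyloxy)-4,5-dimethoxybenzoyl]oxy}-3,4-dimethoxyphenyl]-1-methoxy-2-oxoethyl}triphenylphosphonium chloride (formed in the flask, racemic) | COc1ccc(C(=O)C(OC)[P+](c2ccccc2)(c2ccccc2)c2ccccc2)c(OC(=O)c2cc(OC)c(OC)cc2OCc2ccccc2)c1OC.[Cl-] | intermediate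
13 | 2-[2-methoxy-2-(triphenylphosphoranylidene)acetyl]-5,6-dimethoxyphenyl 2-(benzyloxy)-4,5-dimethoxybenzoate | COc1ccc(C(=O)C(OC)=P(c2ccccc2)(c2ccccc2)c2ccccc2)c(OC(=O)c2cc(OC)c(OC)cc2OCc2ccccc2)c1OC | intermediate
14 | 1,2-oxaphosphetane fused across C2–C3 of the chroman-4-one, with O on C2 and the pentacoordinate PPh3 phosphorus on C3 (formed in the flask, racemic, cis ring fusion) | COc1ccc2C(=O)C3(OC)C(c4cc(OC)c(OC)cc4OCc4ccccc4)(OP3(c3ccccc3)(c3ccccc3)c3ccccc3)Oc2c1OC | intermediate
15 | 2-[2-(benzyloxy)-4,5-dimethoxyphenyl]-3,7,8-trimethoxy-4H-chromen-4-one | COc1cc(OCc2ccccc2)c(-c2oc3c(OC)c(OC)ccc3c(=O)c2OC)cc1OC | intermediate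
16 | 2-(2-hydroxy-4,5-dimethoxyphenyl)-3,7,8-trimethoxy-4H-chromen-4-one | COc1cc(O)c(-c2oc3c(OC)c(OC)ccc3c(=O)c2OC)cc1OC | target

**Step count**
Total steps: 9. Longest linear sequence: 9 steps (from 1 through steps 1 to 9); aldehyde 6 enters at step 4 and phosphonium salt 10 at step 7.

**Steps most likely to fail**

Step 8 (key step). The fully substituted, methoxy-bearing ylide carbon may add too slowly to the electron-rich, ortho-substituted aroyl ester carbonyl, so that acyl migration to the enolate oxygen or thermal decomposition takes over. The fallback sets out from 13 and comes back at 15, replacing the olefination by a Baker–Venkataraman sequence. The phosphorus is removed reductively from 13 with Zn dust in AcOH (protonation at carbon, then reductive C–P cleavage with release of Ph3P), which should give 2-(2-methoxyacetyl)-5,6-dimethoxyphenyl 2-(benzyloxy)-4,5-dimethoxybenzoate F1. Treatment of F1 with KOtBu in THF (0 °C to rt) should move the aroyl group from the phenol oxygen to the methoxy-bearing carbon and give 1-[2-(benzyloxy)-4,5-dimethoxyphenyl]-3-(2-hydroxy-3,4-dimethoxyphenyl)-2-methoxypropane-1,3-dione F2. Cyclodehydration of F2 (cat. p-TsOH, toluene, reflux) then closes ring C to 15.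

Step 7. The non-stabilised ylide may attack the aryl ester in competition with the acid chloride (cleavage or transfer of the aroyl group), or the product ylide may be O-acylated by unreacted acid chloride. The fallback sets out from 6 (using 5 and 10 as in the route) and comes back at 13; it builds the ylide on ring A before the aryl ester exists and forms the ester last.
- 6 is benzylated (BnBr, K2CO3, DMF) to 2-(benzyloxy)-3,4-dimethoxybenzaldehyde F3, which carries neither the aryl ester nor ring B.
- F3 is oxidised (NaClO2, NaH2PO4, 2-methyl-2-butene) to 2-(benzyloxy)-3,4-dimethoxybenzoic acid F4 and converted with (COCl)2 and cat. DMF into 2-(benzyloxy)-3,4-dimethoxybenzoyl chloride F5.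
- F5 is added at −78 °C to two equivalents of 11 (from 10 and n-BuLi) to give 1-[2-(benzyloxy)-3,4-dimethoxyphenyl]-2-methoxy-2-(triphenylphosphoranylidene)ethanone F6.
- Hydrogenolysis (H2, Pd/C, EtOAc) should free the phenol 1-(2-hydroxy-3,4-dimethoxyphenyl)-2-methoxy-2-(triphenylphosphoranylidene)ethanone F7.
- O-aroylation of the phenol of F7 with 5 (Et3N, CH2Cl2, 0 °C) gives 13, which may go on to 15 in the same flask.

Step 5. Hypochlorous acid may escape the scavenger and chlorinate the trialkoxy ring B, or the aryl ester may be hydrolysed in the aqueous buffer. The fallback sets out from 6 and 5 and comes back at 8; the carboxyl group is made before ring B is attached and is unmasked without an oxidant.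
- 6 is oxidised with Ag2O in aqueous NaOH to 2-hydroxy-3,4-dimethoxybenzoic acid F8, an acid that can also be bought.
- The carboxylate of F8 is alkylated selectively (allyl bromide, KHCO3, DMF) to prop-2-en-1-yl 2-hydroxy-3,4-dimethoxybenzoate F9.
- The phenol of F9 is aroylated with 5 (Et3N, cat. DMAP, CH2Cl2) to prop-2-en-1-yl 2-{[2-(benzyloxy)-4,5-dimethoxybenzoyl]oxy}-3,4-dimethoxybenzoate F10.
- The allyl ester of F10 is cleaved with cat. Pd(PPh3)4 and PhSiH3 in CH2Cl2, a non-nucleophilic allyl acceptor that spares the aryl ester, to give 8.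

**Further compounds**
F1 | step 8 | 2-(2-methoxyacetyl)-5,6-dimethoxyphenyl 2-(benzyloxy)-4,5-dimethoxybenzoate | COc1ccc(C(=O)COC)c(OC(=O)c2cc(OC)c(OC)cc2OCc2ccccc2)c1OC
F2 | step 8 | 1-[2-(benzyloxy)-4,5-dimethoxyphenyl]-3-(2-hydroxy-3,4-dimethoxyphenyl)-2-methoxypropane-1,3-dione (racemic) | COc1ccc(C(=O)C(OC)C(=O)c2cc(OC)c(OC)cc2OCc2ccccc2)c(O)c1OC
F3 | step 7 | 2-(benzyloxy)-3,4-dimethoxybenzaldehyde | COc1ccc(C=O)c(OCc2ccccc2)c1OC
F4 | step 7 | 2-(benzyloxy)-3,4-dimethoxybenzoic acid | COc1ccc(C(=O)O)c(OCc2ccccc2)c1OC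
F5 | step 7 | 2-(benzyloxy)-3,4-dimethoxybenzoyl chloride | COc1ccc(C(=O)Cl)c(OCc2ccccc2)c1OC
F6 | step 7 | 1-[2-(benzyloxy)-3,4-dimethoxyphenyl]-2-methoxy-2-(triphenylphosphoranylidene)ethanone | COc1ccc(C(=O)C(OC)=P(c2ccccc2)(c2ccccc2)c2ccccc2)c(OCc2ccccc2)c1OC
F7 | step 7 | 1-(2-hydroxy-3,4-dimethoxyphenyl)-2-methoxy-2-(triphenylphosphoranylidene)ethanone | COc1ccc(C(=O)C(OC)=P(c2ccccc2)(c2ccccc2)c2ccccc2)c(O)c1OC
F8 | step 5 | 2-hydroxy-3,4-dimethoxybenzoic acid | COc1ccc(C(=O)O)c(O)c1OC
F9 | step 5 | prop-2-en-1-yl 2-hydroxy-3,4-dimethoxybenzoate | C=CCOC(=O)c1ccc(OC)c(OC)c1O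
F10 | step 5 | prop-2-en-1-yl 2-{[2-(benzyloxy)-4,5-dimethoxybenzoyl]oxy}-3,4-dimethoxybenzoate | COc1ccc(C(=O)OCC=C)c(OC(=O)c2cc(OC)c(OC)cc2OCc2ccccc2)c1OC
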